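**Strategy.** Everything rests on assembling the benzene ring of the indole from an acyclic chain by cutting C3a–C7a and C6–C7. The feature exploited is the 1,3-placement of the benzenoid bromines. C5 lies para and C7 ortho to N1, and these carbons trace back to the internal alkene carbon of a conjugated enyne and to the outer carbon of an ynamide. Trimethylsilyl groups parked there become bromine later by ipso substitution under nitrogen activation. One thermal intramolecular [4+2] cycloaddition closes the five-membered ring and the six-membered ring at once. Its precursor is an N-methoxycarbonyl silyl ynamide tied through an ethylene chain to a 2-silyl-1-en-3-yne.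

Key step: step 5

Assumption: in the double ipso bromination the less crowded C5 silane is taken to react before the C7 silane; the reverse order would converge on the same dibromide.

Design remark: the methyl carbamate stays on nitrogen because it should tolerate the thermolysis, which a tert-butyl carbamate would not, and it still lets nitrogen activate C5 and C7. Trimethylsilyl is kept on both carbons because bulkier silanes resist ipso bromination.

Step 1
Reactants: 1 but-3-yn-1-amine; 2 methyl chloroformate
Product: 3 methyl but-3-yn-1-ylcarbamate
Conditions: aq NaOH (1.2 equiv), CH2Cl2, 0 °C → rt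
Reagents that add atoms: none
Why: Schotten–Baumann N-acylation, in which the primary amine outcompetes water for the chloroformate and the terminal alkyne is a spectator.

Step 2
Reactants: 3 methyl but-3-yn-1-ylcarbamate; 4 (1-bromovinyl)trimethylsilane
Product: 5 methyl [5-(trimethylsilyl)hex-5-en-3-yn-1-yl]carbamate
Conditions: Pd(PPh3)2Cl2 (3 mol %), CuI (6 mol %), Et3N (3 equiv), THF, degassed, rt → 45 °C
Reagents that add atoms: none
Why: Sonogashira coupling, in which zerovalent palladium inserts into the vinylic C–Br bond of 4 and the copper acetylide of 3 delivers the alkynyl group, while the carbamate N–H and the vinyl C–Si bond are inert to the mild amine medium.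

Step 3
Reactants: 6 ethynyltrimethylsilane
Product: 7 (bromoethynyl)trimethylsilane
Conditions: NBS (1.1 equiv), AgNO3 (10 mol %), acetone, rt, dark; pentane extraction, used without distillation
Reagents that add atoms: N-bromosuccinimide, O=C1CCC(=O)N1Br
Why: Silver-catalysed electrophilic bromination of a terminal alkyne exchanges only the acetylenic C–H under neutral conditions and leaves the C–Si bond intact.

Step 4
Reactants: 5 methyl [5-(trimethylsilyl)hex-5-en-3-yn-1-yl]carbamate; 7 (bromoethynyl)trimethylsilane
Product: 10 methyl N-[5-(trimethylsilyl)hex-5-en-3-yn-1-yl]-N-[(trimethylsilyl)ethynyl]carbamate, via N-potassium carbamate 8 (not isolated), via N-copper carbamate 9 (not isolated)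
Conditions: KN(SiMe3)2 (1.0 equiv), pyridine–THF, 0 °C; CuI (1.0 equiv), rt, 2 h; 7 (1.8 equiv) in THF, slow addition, rt, 20 h
Reagents that add atoms: none
Why: Copper-mediated N-alkynylation of a carbamate with a 1-bromoalkyne (Ullmann-type C(sp)–N coupling), in which the preformed monovalent copper amide couples at room temperature and so spares the base- and heat-sensitive alkynyl silane and the enyne.

Step 5
Reactants: 10 methyl N-[5-(trimethylsilyl)hex-5-en-3-yn-1-yl]-N-[(trimethylsilyl)ethynyl]carbamate
Product: 12 methyl 5,7-bis(trimethylsilyl)indoline-1-carboxylate, via cyclic allene 11 (not isolated)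
Conditions: BHT (1 equiv), toluene (0.05 M), degassed, sealed tube, 180 °C
Reagents that add atoms: none
Why: The ynamide triple bond (2π) adds across the tethered conjugated enyne (4π, C3a≡C4–C5=C6), concertedly or through a short-lived diradical, to give the strained cyclohexa-1,2,4-triene 11 (allene C3a=C4=C5), and transfer of one hydrogen from the C6 methylene to the central allene carbon C4, relayed by BHT, releases the strain and delivers the arene. The closest known reaction type is the thermal intramolecular enyne–ynamide [4+2] cycloaddition (a dehydro-Diels–Alder benzannulation) that converts N-(hex-5-en-3-ynyl) ynamides into indolines. The five-membered ring closes when C3a bonds to C7a across the three-atom N1–C2–C3 tether, a closure that is 5-exo-dig towards both triple bonds, and the six-membered ring closes by the cycloaddition itself when C6 bonds to C7. No stereocentre is formed. Regiochemistry is not open to choice, because the short tether lets only the nitrogen-bearing alkyne carbon reach C3a, so the silylated terminus must meet the unsubstituted CH2 end of the alkene and silicon ends up on C5 and C7. The remaining needs are ring closure ahead of intermolecular reaction and survival of both C–Si bonds, which dilution, a neutral aprotic degassed medium and the radical inhibitor should secure.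

Step 6
Reactants: 12 methyl 5,7-bis(trimethylsilyl)indoline-1-carboxylate
Product: 14 methyl 5,7-dibromoindoline-1-carboxylate, via 5-bromo-7-silyl indoline carbamate 13 (not isolated)
Conditions: Br2 (2.2 equiv), dry CH2Cl2, −78 °C → rt, dark
Reagents that add atoms: bromine, BrBr
Why: Electrophilic ipso bromodesilylation, in which attack at each silicon-bearing carbon gives an arenium ion stabilised by the β-silicon effect and by the para or ortho carbamate nitrogen before Me3SiBr departs, while C4–H and C6–H are meta to nitrogen and should stay untouched.

Step 7
Reactants: 14 methyl 5,7-dibromoindoline-1-carboxylate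
Product: 16 5,7-dibromoindoline, via potassium indoline-1-carboxylate salt 15 (not isolated)
Conditions: KOH (10 equiv), aq EtOH, N2, reflux
Reagents that add atoms: none
Why: Alkaline carbamate hydrolysis (BAc2 saponification, then decarboxylation of the carbamate salt) is eased by the electron-poor dibromoaniline nitrogen, and aryl bromides lacking strong acceptor groups are not displaced by hydroxide.

Step 8
Reactants: 16 5,7-dibromoindoline
Product: 17 5,7-dibromoindole
Conditions: DDQ (2,3-dichloro-5,6-dicyano-1,4-benzoquinone, 1.05 equiv), toluene, rt
Reagents that add atoms: none
Why: Quinone dehydrogenation of an indoline, in which hydride abstraction next to the free amine nitrogen followed by proton loss aromatises the five-membered ring, a standard indoline-to-indole oxidation that leaves aryl bromides alone.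

Step 9
Reactants: 17 5,7-dibromoindole
Product: 18 3,5,7-tribromoindole
Conditions: NBS (1.0 equiv), DMF, 0 °C, dark
Reagents that add atoms: N-bromosuccinimide, O=C1CCC(=O)N1Br
Why: Electrophilic aromatic substitution of an N–H indole with one equivalent of NBS should go to C3, the most nucleophilic position, since the brominated benzene ring is deactivated and C2 reacts only with excess reagent.

**Compound list**

1 | but-3-yn-1-amine | NCCC#C | starting material
2 | methyl chloroformate | COC(=O)Cl | starting material
3 | methyl but-3-yn-1-ylcarbamate | COC(=O)NCCC#C | intermediate
4 | (1-bromovinyl)trimethylsilane | C=C(Br)[Si](C)(C)C | starting material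
5 | methyl [5-(trimethylsilyl)hex-5-en-3-yn-1-yl]carbamate | COC(=O)NCCC#CC(=C)[Si](C)(C)C | intermediate
6 | ethynyltrimethylsilane | C#C[Si](C)(C)C | starting material
7 | (bromoethynyl)trimethylsilane | BrC#C[Si](C)(C)C | intermediate
8 | potassium (methoxycarbonyl)[5-(trimethylsilyl)hex-5-en-3-yn-1-yl]azanide | COC(=O)[N-]CCC#CC(=C)[Si](C)(C)C.[K+] | intermediate
9 | monovalent copper (methoxycarbonyl)[5-(trimethylsilyl)hex-5-en-3-yn-1-yl]azanide | COC(=O)N([Cu])CCC#CC(=C)[Si](C)(C)C | intermediate
10 | methyl N-[5-(trimethylsilyl)hex-5-en-3-yn-1-yl]-N-[(trimethylsilyl)ethynyl]carbamate | COC(=O)N(CCC#CC(=C)[Si](C)(C)C)C#C[Si](C)(C)C | intermediate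
11 | methyl 5,7-bis(trimethylsilyl)-2,3-dihydro-6H-indole-1-carboxylate, cyclic allene with cumulated C3a=C4=C5, a C6 methylene and C7=C7a | COC(=O)N1CCC2=C=C([Si](C)(C)C)CC([Si](C)(C)C)=C12 | intermediate
12 | methyl 5,7-bis(trimethylsilyl)indoline-1-carboxylate | COC(=O)N1CCc2cc([Si](C)(C)C)cc([Si](C)(C)C)c21 | intermediate
13 | methyl 5-bromo-7-(trimethylsilyl)indoline-1-carboxylate | COC(=O)N1CCc2cc(Br)cc([Si](C)(C)C)c21 | intermediate
14 | methyl 5,7-dibromoindoline-1-carboxylate | COC(=O)N1CCc2cc(Br)cc(Br)c21 | intermediate
15 | potassium 5,7-dibromoindoline-1-carboxylate | [K+].[O-]C(=O)N1CCc2cc(Br)cc(Br)c21 | intermediate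
16 | 5,7-dibromoindoline | Brc1cc(Br)c2NCCc2c1 | intermediate
17 | 5,7-dibromoindole | Brc1cc(Br)c2[nH]ccc2c1 | intermediate
18 | 3,5,7-tribromoindole | Brc1cc(Br)c2[nH]cc(Br)c2c1 | target

**Total step count:** 9

**Longest linear sequence:** 8 steps (1, 2, 4, 5, 6, 7, 8, 9); step 3 is a one-step side branch.

**Steps most likely to fail**

1. **Step 5.**
   - **Risk:** Crowding between the alkynyl silane, the carbamate and the incoming CH2 terminus may slow the cycloaddition. Thermal oligomerisation of the ynamide or loss of silicon could then overtake ring closure.
   - **Fallback:** This sets out from 10. Only the alkynyl silane is removed (K2CO3 cat., MeOH, 0 °C; the vinyl silane is inert) to give methyl N-ethynyl-N-[5-(trimethylsilyl)hex-5-en-3-yn-1-yl]carbamate F1. Its unhindered 2π partner should cyclise under the same thermolysis to methyl 5-(trimethylsilyl)indoline-1-carboxylate F2. KOH in refluxing aq EtOH should then free 5-(trimethylsilyl)indoline F3. NBS (2 equiv, DMF, 0 °C) should exchange silicon at C5 and brominate C7–H ortho to the free amine, which rejoins the route at 16. The C7 bromine is then placed by amine-directed substitution and not by a placeholder.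

2. **Step 4.**
   - **Risk:** Copper-promoted homocoupling of the bromoalkyne and cleavage of its C(sp)–Si bond may outrun C–N bond formation.
   - **Fallback:** This sets out from 5, which is deprotonated with KN(SiMe3)2 in toluene at 0 °C and treated with commercial phenyl[(trimethylsilyl)ethynyl]iodonium triflate. Addition of the nitrogen anion to the β-carbon of the alkynyl iodonium, loss of iodobenzene and a 1,2-silyl shift should deliver 10 directly, without copper and by a hypervalent-iodine alkynyl transfer. No new compound arises on this way (F0).

3. **Step 6.**
   - **Risk:** Exchange at crowded C7 may stall after the first bromination, or traces of HBr may cause protodesilylation.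
   - **Fallback:** This sets out from 12. The carbamate is cleaved first (KOH, aq EtOH, reflux) to give 5,7-bis(trimethylsilyl)indoline F4, which is treated with NBS (2 equiv, DMF, 0 °C). The free amine activates both positions far more strongly. A position that has lost silicon is still ortho or para to nitrogen and is brominated by ordinary substitution, so all channels should converge on 16, where the route is rejoined.

**Further compounds**

F1 | step 5 | methyl N-ethynyl-N-[5-(trimethylsilyl)hex-5-en-3-yn-1-yl]carbamate | COC(=O)N(C#C)CCC#CC(=C)[Si](C)(C)C
F2 | step 5 | methyl 5-(trimethylsilyl)indoline-1-carboxylate | COC(=O)N1CCc2cc([Si](C)(C)C)ccc21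
F3 | step 5 | 5-(trimethylsilyl)indoline | C[Si](C)(C)c1ccc2NCCc2c1
F0 | step 4 | none | none
F4 | step 6 | 5,7-bis(trimethylsilyl)indoline | C[Si](C)(C)c1cc([Si](C)(C)C)c2NCCc2c1
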